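Friday's run, charged at 0.17 M, is flat from 2.50 h to 8.00 h, with a target-to-isomer ratio near 10.4. Tuesday's run, the flask you are asked about, stands near 17.4 at 4.00 h, a higher ratio than Friday's. At one temperature, two isomers in simple solution equilibrium keep one ratio whatever the charge, so suppose that excess target leaves solution.

| flask | substrate | remark | time |
|---|---|---|---|
| Tuesday's | 0.25 M | the very flask that is asked about, followed so far |  |
| Friday's | 0.17 M | run made earlier |  |
| flask | 0.25 M |  | 10 h |

| run | time / h | target / % | isomer of the product / % |
|---|---|---|---|
| Tuesday's | 0.333 | 84.2 | 13.2 |
| Tuesday's | 0.667 | 89.7 | 7.9 |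
| Tuesday's | 1.50 | 91.4 | 5.9 |
| Tuesday's | 4.00 | 92.0 | 5.3 |
| Friday's | 0.833 | 86.5 | 9.7 |
| Friday's | 2.50 | 88.8 | 8.4 |
| Friday's | 5.00 | 88.1 | 8.8 |
| Friday's | 8.00 | 88.3 | 8.5 |

(readings scatter by 0.3 percentage points)

- what was read earlier has a scatter of 0.3 percentage points, one standard deviation
- a reading or a percentage of target counts all its forms, free or not
- the reaction counts as stopped when no species that holds the substrate changes by six tenths of a point or more over the second half of the time

1. which holds at 10 h: what has brought the reaction to rest, or that it has not come to rest (all of the substrate has reacted / it is still moving / forward and back rates have come level)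
2. amount of target at 10 h, in percent of the substrate charged
3. amount of isomer of the product at 10 h, in percent of the substrate charged

Follow one charged molecule. If what stays beside the excess stands at fixed concentrations, its chance of ending as isomer is that resting concentration over the charge. Friday's 3 flat readings average 8.57%, and this mean times Friday's charge is my reading of c(isomer) at rest, the level left under thermodynamic control: 14.6 mM. Over 0.25 M that is 5.83%. Friday's target likewise leaves 19.7 mM outside target, so I reckon target at 92.1%. The remaining 2.07% I take as substrate, and since Friday's run stands flat with that share so taken, my answer for this flask is that forward and back rates have come level.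

The weak link is the fixed concentration. Tuesday's last isomer reading gives 13.2 mM, so it lies 0.53 percentage points below my figure. That is one reading with a scatter of 0.3 points, while the mean carried over from Friday has about 0.12 points, so I keep 5.83%.

The forecast says forward and back rates have come level, with target 92% (91.3% to 92.7%) and isomer 5.4% (4.8% to 5.9%): “Some target must be bound or out of solution”. Its isomer lies nearer Tuesday's last reading than mine does.

The flask gives forward and back rates have come level, with target 92.0% and isomer 5.74%.

    crystals ⇌ target, rate k1*(cs1 - [target]) while solid is left; crystals form when [target] > cs1 (solubility = 2.70 mM, k = 0.130 s⁻¹)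
    substrate ⇌ target (K = 0.470, k = 0.00810 s⁻¹)
    target ⇌ isomer of the product (k = 0.00140 s⁻¹)
    substrate ⇌ isomer of the product (K = 2.50, k = 0.00260 s⁻¹)

Crystals hold 90.9% of the charge at 10.0 h, counted within target. The flask's isomer is 14.4 mM, against the 14.6 mM carried from Friday's run. Put over the neighbour's charge of 1.0 M, that concentration is 1.44%, and the neighbour holds 1.44% isomer at 10.0 h.

All runs stem from a simulated flask with made-up constants.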